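**Plan**
- Retrosynthesis: the two MOM acetals are removed last. Ring B is then cut at the two C–C bonds that join its two CH carbons to the neighbouring ether-bearing carbons, giving a ring A 1-aryloxy-3-(methoxymethoxy)acetone and a 2-substituted 3-(dimethylamino)acrolein.
- Enabling feature: ring B is a 2,6-dioxygenated phenol. Its C–OH carbon and the two flanking C–O carbons are the carbonyl and α-carbons of a 1,3-dioxygenated acetone, and the carbon carrying the quaternary centre lies para to that OH between two CH carbons, as C2 of a malonaldehyde.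
- Ketone: the O–CH2 bond comes from phenoxide opening of glycidyl MOM ether followed by oxidation, the phenol oxygen from MOM-directed ortho-lithiation/borylation/oxidation, and the aryl–C(quaternary) bond from copper-catalysed SN2′ arylation of farnesyl phosphate.
- Enaminal: aminomethylenation of an aldehyde obtained by two Matteson homologations of the tertiary allylboronate from copper-catalysed SN2′ borylation of farnesyl carbonate.
- Forward order: ring A is bought, the farnesyl chain is attached, then the ring oxygen and the ketone side chain; fragment 2 is built separately; ring B is the only ring formed (step 12); deprotection ends the route.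
- Stereochemistry: the R centre arises from aryl delivery to the Re face of C3 of farnesyl phosphate, the S centre from boron delivery to the Si face of C3 of farnesyl carbonate followed by stereoretentive 1,2-migrations; both are catalyst-controlled, and all E-alkenes come from farnesol.

Key step: step 12

Remark: glycidol is used as the racemate, so 12 is a mixture of carbinol epimers that converge on oxidation to 13; the sense of induction of each copper catalyst is assumed to follow the geranyl-type cases, and the ligand antipode is chosen accordingly.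

**Fragment 1 (ring A ketone)**

Step 1
Reactants: 1 (2E,6E)-farnesol
Product: 2 diethyl (2E,6E)-3,7,11-trimethyldodeca-2,6,10-trien-1-yl phosphate
Conditions: ClP(O)(OEt)2, Et3N, DMAP (cat.), CH2Cl2, 0 °C
Reagents that add atoms: diethyl chlorophosphate, CCOP(=O)(Cl)OCC
Why: O-phosphorylation of a primary allylic alcohol under amine base is routine, leaves the E-alkenes untouched and installs the leaving group needed for copper-catalysed SN2′ substitution.

Step 2
Reactants: 3 1-bromo-4-(methoxymethoxy)benzene; 2 diethyl farnesyl phosphate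
Product: 6 1-(methoxymethoxy)-4-[(3R,6E)-3,7,11-trimethyldodeca-1,6,10-trien-3-yl]benzene, via 4-(methoxymethoxy)phenyllithium 4 (not isolated), via diethyl[4-(methoxymethoxy)phenyl]aluminium 5 (not isolated)
Conditions: n-BuLi, THF, −78 °C; Et2AlCl, −78 °C → rt; then 2, CuCl2·2H2O (cat.), chiral sulfonate-bearing N-heterocyclic carbene (as its silver complex made from the imidazolinium salt and Ag2O), THF, −30 °C
Reagents that add atoms: none
Why: Copper-catalysed enantioselective allylic substitution (SN2′) of E-trisubstituted allylic phosphates with aryl(dialkyl)aluminium reagents made from aryllithiums is established on geranyl-type phosphates, and the chiral carbene–copper aryl complex should deliver the aryl group to the Re face of C3, which sets the R quaternary centre.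

Step 3
Reactants: 6 1-(methoxymethoxy)-4-[(3R,6E)-3,7,11-trimethyldodeca-1,6,10-trien-3-yl]benzene
Product: 9 2-(methoxymethoxy)-5-[(3R,6E)-3,7,11-trimethyldodeca-1,6,10-trien-3-yl]phenol, via ortho-lithiated arene 7 (not isolated), via dimethyl arylboronate 8 (not isolated)
Conditions: s-BuLi, TMEDA, THF, −78 °C; B(OMe)3, −78 °C → rt; then H2O2, aq NaOH, 0 °C
Reagents that add atoms: hydrogen peroxide, OO
Why: Directed ortho-metalation by the MOM ether (its two ortho positions are equivalent), borylation and oxidative C–B to C–O conversion is the standard entry to catechol mono-MOM ethers, the quaternary carbon offers no benzylic hydrogen and basic peroxide leaves isolated alkenes alone.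

Step 4
Reactants: 10 glycidol (racemic oxiran-2-ylmethanol)
Product: 11 2-[(methoxymethoxy)methyl]oxirane (racemic)
Conditions: MOMCl, i-Pr2NEt, CH2Cl2, 0 °C → rt
Reagents that add atoms: chloromethyl methyl ether, COCCl
Why: Acetalisation of the primary alcohol under hindered amine base is a routine MOM protection that leaves the epoxide intact.

Step 5
Reactants: 9 2-(methoxymethoxy)-5-[(3R,6E)-3,7,11-trimethyldodeca-1,6,10-trien-3-yl]phenol; 11 2-[(methoxymethoxy)methyl]oxirane
Product: 12 1-(methoxymethoxy)-3-{2-(methoxymethoxy)-5-[(3R,6E)-3,7,11-trimethyldodeca-1,6,10-trien-3-yl]phenoxy}propan-2-ol (both carbinol epimers)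
Conditions: K2CO3 (0.5 equiv), DMF, 90 °C
Reagents that add atoms: none
Why: Phenoxide opening of a terminal epoxide by SN2 attack at the unsubstituted carbon is the standard route to 1-aryloxy-3-alkoxypropan-2-ols, and the new carbinol centre is of no consequence because it is oxidised next.

Step 6
Reactants: 12 1-(methoxymethoxy)-3-{2-(methoxymethoxy)-5-[(3R,6E)-3,7,11-trimethyldodeca-1,6,10-trien-3-yl]phenoxy}propan-2-ol
Product: 13 1-(methoxymethoxy)-3-{2-(methoxymethoxy)-5-[(3R,6E)-3,7,11-trimethyldodeca-1,6,10-trien-3-yl]phenoxy}propan-2-one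
Conditions: Dess–Martin periodinane, CH2Cl2, 0 °C → rt
Reagents that add atoms: none
Why: Dess–Martin oxidation of a secondary alcohol to the ketone runs under near-neutral conditions that spare the MOM ethers and all alkenes, and it removes the carbinol stereocentre.

**Fragment 2 (enaminal)**

Step 7
Reactants: 1 (2E,6E)-farnesol
Product: 14 methyl (2E,6E)-3,7,11-trimethyldodeca-2,6,10-trien-1-yl carbonate
Conditions: ClCO2Me, pyridine, CH2Cl2, 0 °C
Reagents that add atoms: methyl chloroformate, COC(=O)Cl
Why: Acylation of the primary allylic alcohol with a chloroformate is routine and provides the carbonate leaving group for the boryl substitution.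

Step 8
Reactants: 14 methyl farnesyl carbonate
Product: 15 4,4,5,5-tetramethyl-2-[(3R,6E)-3,7,11-trimethyldodeca-1,6,10-trien-3-yl]-1,3,2-dioxaborolane
Conditions: B2pin2, Cu(OTf)2 (cat.), chiral imidazolinium salt (N-heterocyclic carbene precursor), NaOMe (substoichiometric), DME, −30 °C
Reagents that add atoms: bis(pinacolato)diboron, CC1(C)OB(OC1(C)C)B1OC(C)(C)C(C)(C)O1
Why: Carbene–copper-catalysed enantioselective SN2′ boryl substitution of E-trisubstituted allylic carbonates is a known route to allylboronates with a boron-bearing quaternary carbon, and the chiral copper–boryl complex should add boron to the Si face of C3 to give the R boronate.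

Step 9
Reactants: 15 tertiary allylboronate
Product: 16 2-[(2S,5E)-2-ethenyl-2,6,10-trimethylundeca-5,9-dien-1-yl]-4,4,5,5-tetramethyl-1,3,2-dioxaborolane
Conditions: BrCH2Cl, n-BuLi, THF, −78 °C → rt
Reagents that add atoms: bromochloromethane, ClCBr
Why: In this Matteson homologation chloromethyllithium generated in the presence of the boronate forms the ate complex and the tertiary allyl group migrates from boron to carbon with retention, so the quaternary centre keeps its spatial arrangement (the descriptor becomes S only through the priority rules).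

Step 10
Reactants: 16 homologated primary boronate
Product: 18 (3R,6E)-3-ethenyl-3,7,11-trimethyldodeca-6,10-dienal, via alpha-chloroboronic ester 17 (not isolated)
Conditions: CH2Cl2, LiN(i-Pr)2, THF, −78 °C → rt; then H2O2, NaH2PO4/Na2HPO4 buffer (pH 8), THF, 0 °C → rt
Reagents that add atoms: dichloromethane, ClCCl; hydrogen peroxide, OO
Why: Matteson homologation with dichloromethyllithium gives the α-chloroboronic ester, whose oxidation at boron produces an α-chloro alkoxide that collapses to the aldehyde, a known one-carbon boronate-to-aldehyde homologation that does not involve the quaternary centre.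

Step 11
Reactants: 18 (3R,6E)-3-ethenyl-3,7,11-trimethyldodeca-6,10-dienal
Product: 19 (2Z)-3-(dimethylamino)-2-[(3S,6E)-3,7,11-trimethyldodeca-1,6,10-trien-3-yl]prop-2-enal
Conditions: t-BuOCH(NMe2)2, toluene, 80 °C
Reagents that add atoms: tert-butoxybis(dimethylamino)methane, CN(C)C(OC(C)(C)C)N(C)C
Why: Aminomethylenation of the α-methylene group of an aldehyde with Bredereck's reagent gives the push–pull enaminal with loss of tert-butanol and dimethylamine, the β-quaternary carbon slows self-aldol condensation, and the alkene geometry is immaterial because both termini enter the arene.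

**Union and completion**

Step 12
Reactants: 13 ring A aryloxy ketone; 19 enaminal
Product: 21 2-(methoxymethoxy)-6-{2-(methoxymethoxy)-5-[(3R,6E)-3,7,11-trimethyldodeca-1,6,10-trien-3-yl]phenoxy}-4-[(3S,6E)-3,7,11-trimethyldodeca-1,6,10-trien-3-yl]phenol, via open-chain keto enal 20 (not isolated)
Conditions: NaOEt (2 equiv), EtOH, slow addition of 13 to 19 (1.3 equiv), rt → 78 °C, argon
Reagents that add atoms: none
Why: Ethoxide forms the enolate at the aryloxy-bearing α-carbon of 13, which adds to the amine-bearing carbon of the push–pull alkene of 19 and expels dimethylamine (addition–elimination) to give 20; the second α-carbon then attacks the aldehyde, and loss of water and tautomerisation of the cyclohexadienone give the phenol. The closest known reaction type is the base-mediated [3+3] condensation of ketones with 2-substituted malonaldehyde equivalents (aminoacroleins, vinamidinium salts, nitromalonaldehyde) to 4-substituted phenols. Ring B closes by a 6-exo-trig aldol addition of the ketone enolate to the aldehyde, and aromatisation drives the final dehydration and enolisation. No stereocentre is formed, and both quaternary centres lack an acidic hydrogen and cannot epimerise under the base. No regiochemical question arises, because both α-carbons of the ketone end in the ring and either orientation of the enaminal gives the same arene. The selectivity required is cross-condensation over self-condensation of the ketone, which the non-enolisable, doubly electrophilic enaminal in excess and the slow addition of 13 should secure.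

Step 13
Reactants: 21 bis-MOM ether with free central hydroxyl
Product: 22 3-{2-hydroxy-5-[(3R,6E)-3,7,11-trimethyldodeca-1,6,10-trien-3-yl]phenoxy}-5-[(3S,6E)-3,7,11-trimethyldodeca-1,6,10-trien-3-yl]benzene-1,2-diol
Conditions: TMSOTf, 2,2′-bipyridyl, MeCN, 0 °C → rt; then H2O
Reagents that add atoms: none
Why: Aryl MOM ethers are cleaved by the trimethylsilyl triflate–2,2′-bipyridyl pair through pyridinium intermediates to silyl ethers that hydrolyse on aqueous work-up, under buffered conditions that should not protonate the trisubstituted alkenes or the vinyl groups.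

**Compound list**
1 | (2E,6E)-farnesol | OC/C=C(\C)CC/C=C(\C)CCC=C(C)C | starting material
2 | diethyl (2E,6E)-3,7,11-trimethyldodeca-2,6,10-trien-1-yl phosphate | CCOP(=O)(OCC)OC/C=C(\C)CC/C=C(\C)CCC=C(C)C | intermediate
3 | 1-bromo-4-(methoxymethoxy)benzene | COCOc1ccc(Br)cc1 | starting material
4 | 4-(methoxymethoxy)phenyllithium | [Li]c1ccc(OCOC)cc1 | intermediate
5 | diethyl[4-(methoxymethoxy)phenyl]aluminium | CC[Al](CC)c1ccc(OCOC)cc1 | intermediate
6 | 1-(methoxymethoxy)-4-[(3R,6E)-3,7,11-trimethyldodeca-1,6,10-trien-3-yl]benzene | C=C[C@@](C)(CC/C=C(\C)CCC=C(C)C)c1ccc(OCOC)cc1 | intermediate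
7 | {2-(methoxymethoxy)-5-[(3R,6E)-3,7,11-trimethyldodeca-1,6,10-trien-3-yl]phenyl}lithium | C=C[C@@](C)(CC/C=C(\C)CCC=C(C)C)c1ccc(OCOC)c([Li])c1 | intermediate
8 | dimethyl {2-(methoxymethoxy)-5-[(3R,6E)-3,7,11-trimethyldodeca-1,6,10-trien-3-yl]phenyl}boronate | C=C[C@@](C)(CC/C=C(\C)CCC=C(C)C)c1ccc(OCOC)c(B(OC)OC)c1 | intermediate
9 | 2-(methoxymethoxy)-5-[(3R,6E)-3,7,11-trimethyldodeca-1,6,10-trien-3-yl]phenol | C=C[C@@](C)(CC/C=C(\C)CCC=C(C)C)c1ccc(OCOC)c(O)c1 | intermediate
10 | glycidol (racemic) | OCC1CO1 | starting material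
11 | 2-[(methoxymethoxy)methyl]oxirane (racemic) | COCOCC1CO1 | intermediate
12 | 1-(methoxymethoxy)-3-{2-(methoxymethoxy)-5-[(3R,6E)-3,7,11-trimethyldodeca-1,6,10-trien-3-yl]phenoxy}propan-2-ol (carbinol epimers) | C=C[C@@](C)(CC/C=C(\C)CCC=C(C)C)c1ccc(OCOC)c(OCC(O)COCOC)c1 | intermediate
13 | 1-(methoxymethoxy)-3-{2-(methoxymethoxy)-5-[(3R,6E)-3,7,11-trimethyldodeca-1,6,10-trien-3-yl]phenoxy}propan-2-one | C=C[C@@](C)(CC/C=C(\C)CCC=C(C)C)c1ccc(OCOC)c(OCC(=O)COCOC)c1 | intermediate
14 | methyl (2E,6E)-3,7,11-trimethyldodeca-2,6,10-trien-1-yl carbonate | COC(=O)OC/C=C(\C)CC/C=C(\C)CCC=C(C)C | intermediate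
15 | 4,4,5,5-tetramethyl-2-[(3R,6E)-3,7,11-trimethyldodeca-1,6,10-trien-3-yl]-1,3,2-dioxaborolane | CC1(C)OB(OC1(C)C)[C@](C)(C=C)CC/C=C(\C)CCC=C(C)C | intermediate
16 | 2-[(2S,5E)-2-ethenyl-2,6,10-trimethylundeca-5,9-dien-1-yl]-4,4,5,5-tetramethyl-1,3,2-dioxaborolane | CC1(C)OB(OC1(C)C)C[C@](C)(C=C)CC/C=C(\C)CCC=C(C)C | intermediate
17 | 2-[(3R,6E)-1-chloro-3-ethenyl-3,7,11-trimethyldodeca-6,10-dien-1-yl]-4,4,5,5-tetramethyl-1,3,2-dioxaborolane (both C1 epimers) | CC1(C)OB(OC1(C)C)C(Cl)C[C@](C)(C=C)CC/C=C(\C)CCC=C(C)C | intermediate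
18 | (3R,6E)-3-ethenyl-3,7,11-trimethyldodeca-6,10-dienal | O=CC[C@](C)(C=C)CC/C=C(\C)CCC=C(C)C | intermediate
19 | (2Z)-3-(dimethylamino)-2-[(3S,6E)-3,7,11-trimethyldodeca-1,6,10-trien-3-yl]prop-2-enal | O=C/C(=C\N(C)C)[C@](C)(C=C)CC/C=C(\C)CCC=C(C)C | intermediate
20 | 6-(methoxymethoxy)-4-{2-(methoxymethoxy)-5-[(3R,6E)-3,7,11-trimethyldodeca-1,6,10-trien-3-yl]phenoxy}-5-oxo-2-[(3S,6E)-3,7,11-trimethyldodeca-1,6,10-trien-3-yl]hex-2-enal (C4 epimers, alkene geometry undefined) | O=CC(=CC(Oc1cc([C@@](C)(C=C)CC/C=C(\C)CCC=C(C)C)ccc1OCOC)C(=O)COCOC)[C@](C)(C=C)CC/C=C(\C)CCC=C(C)C | intermediate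
21 | 2-(methoxymethoxy)-6-{2-(methoxymethoxy)-5-[(3R,6E)-3,7,11-trimethyldodeca-1,6,10-trien-3-yl]phenoxy}-4-[(3S,6E)-3,7,11-trimethyldodeca-1,6,10-trien-3-yl]phenol | C=C[C@@](C)(CC/C=C(\C)CCC=C(C)C)c1ccc(OCOC)c(Oc2cc([C@](C)(C=C)CC/C=C(\C)CCC=C(C)C)cc(OCOC)c2O)c1 | intermediate
22 | 3-{2-hydroxy-5-[(3R,6E)-3,7,11-trimethyldodeca-1,6,10-trien-3-yl]phenoxy}-5-[(3S,6E)-3,7,11-trimethyldodeca-1,6,10-trien-3-yl]benzene-1,2-diol | C=C[C@@](C)(CC/C=C(\C)CCC=C(C)C)c1ccc(O)c(Oc2cc([C@](C)(C=C)CC/C=C(\C)CCC=C(C)C)cc(O)c2O)c1 | target

**Step count**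
Total: 13 steps. Longest linear sequence: 7 steps (steps 1, 2, 3, 5, 6, 12, 13; the fragment 2 branch, steps 7–13, is equally long).

**Steps most likely to fail**

Step 12. Self-aldol condensation of ketone 13 may outrun the cross-condensation with the weakly electrophilic, sterically shielded enaminal, or the sequence may stall at the open-chain stage before ring closure and aromatisation. The fallback builds the diaryl ether by C–O coupling instead; it sets out from phosphate 2 and phenol 9 and returns at target 22. 4-Bromocatechol is protected (MOMCl, i-Pr2NEt) as 4-bromo-1,2-bis(methoxymethoxy)benzene F1. The copper-catalysed SN2′ arylation of 2 is run as in step 2 with the antipodal ligand and should give 1,2-bis(methoxymethoxy)-4-[(3S,6E)-3,7,11-trimethyldodeca-1,6,10-trien-3-yl]benzene F2. Ortho-lithiation (s-BuLi, TMEDA, THF, −78 °C) at the position next to a MOM ether that is not blocked by the quaternary carbon, then quenching with 1,2-diiodoethane, should give 1-iodo-2,3-bis(methoxymethoxy)-5-[(3S,6E)-3,7,11-trimethyldodeca-1,6,10-trien-3-yl]benzene F3. Ullmann ether coupling of F3 with 9 (CuI, picolinic acid, K3PO4, DMSO, 90 °C) should give 1,2-bis(methoxymethoxy)-3-{2-(methoxymethoxy)-5-[(3R,6E)-3,7,11-trimethyldodeca-1,6,10-trien-3-yl]phenoxy}-5-[(3S,6E)-3,7,11-trimethyldodeca-1,6,10-trien-3-yl]benzene F4. Cleavage of its three MOM ethers under the conditions of step 13 leads to 22.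

Step 11. The aldehyde may undergo aldol self-condensation, or react only sluggishly at the methylene group next to the quaternary carbon, so that conversion to the enaminal stays incomplete. The fallback sets out from aldehyde 18 and returns at enaminal 19. Condensation with dimethylamine (Me2NH in THF, K2CO3, 0 °C → rt) should give (1E,3S,6E)-3-ethenyl-N,N,3,7,11-pentamethyldodeca-1,6,10-trien-1-amine F5. C-Formylation of this enamine with (chloromethylene)dimethyliminium chloride (Et3N, CH2Cl2, 0 °C), the classical vinamidinium synthesis, should give the symmetrical vinamidinium salt [3-(dimethylamino)-2-[(3S,6E)-3,7,11-trimethyldodeca-1,6,10-trien-3-yl]prop-2-en-1-ylidene]dimethylammonium chloride F6. Partial hydrolysis of F6 with aqueous K2CO3 gives 19.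

Step 8. Facial discrimination between the methyl group and the homogeranyl chain at the alkene terminus may be poor, or some boron may end at the primary carbon (SN2). Either would lower the enantiomeric purity of fragment 2 and lead to a diastereomer of the target that is hard to remove. The fallback sets out from carbonate 14 and returns at aldehyde 18. Iridium-catalysed branched-selective asymmetric allylic alkylation with dimethyl malonate ([Ir(cod)Cl]2, chiral phosphoramidite ligand, NaN(SiMe3)2, ZnI2, THF, rt), a reaction type known to form all-carbon quaternary centres from trisubstituted allylic carbonates, should give dimethyl 2-[(3S,6E)-3,7,11-trimethyldodeca-1,6,10-trien-3-yl]propanedioate F7. Krapcho demethoxycarbonylation (LiCl, wet DMSO, 150 °C) gives methyl (3R,6E)-3-ethenyl-3,7,11-trimethyldodeca-6,10-dienoate F8, and reduction with i-Bu2AlH (toluene, −78 °C) gives 18.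

Further compounds
F1 | step 12 | 4-bromo-1,2-bis(methoxymethoxy)benzene | COCOc1ccc(Br)cc1OCOC
F2 | step 12 | 1,2-bis(methoxymethoxy)-4-[(3S,6E)-3,7,11-trimethyldodeca-1,6,10-trien-3-yl]benzene | C=C[C@](C)(CC/C=C(\C)CCC=C(C)C)c1ccc(OCOC)c(OCOC)c1
F3 | step 12 | 1-iodo-2,3-bis(methoxymethoxy)-5-[(3S,6E)-3,7,11-trimethyldodeca-1,6,10-trien-3-yl]benzene | C=C[C@](C)(CC/C=C(\C)CCC=C(C)C)c1cc(I)c(OCOC)c(OCOC)c1
F4 | step 12 | 1,2-bis(methoxymethoxy)-3-{2-(methoxymethoxy)-5-[(3R,6E)-3,7,11-trimethyldodeca-1,6,10-trien-3-yl]phenoxy}-5-[(3S,6E)-3,7,11-trimethyldodeca-1,6,10-trien-3-yl]benzene | C=C[C@@](C)(CC/C=C(\C)CCC=C(C)C)c1ccc(OCOC)c(Oc2cc([C@](C)(C=C)CC/C=C(\C)CCC=C(C)C)cc(OCOC)c2OCOC)c1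
F5 | step 11 | (1E,3S,6E)-3-ethenyl-N,N,3,7,11-pentamethyldodeca-1,6,10-trien-1-amine | CN(C)/C=C/[C@](C)(C=C)CC/C=C(\C)CCC=C(C)C
F6 | step 11 | [3-(dimethylamino)-2-[(3S,6E)-3,7,11-trimethyldodeca-1,6,10-trien-3-yl]prop-2-en-1-ylidene]dimethylammonium chloride | CN(C)C=C(C=[N+](C)C)[C@](C)(C=C)CC/C=C(\C)CCC=C(C)C.[Cl-]
F7 | step 8 | dimethyl 2-[(3S,6E)-3,7,11-trimethyldodeca-1,6,10-trien-3-yl]propanedioate | COC(=O)C(C(=O)OC)[C@](C)(C=C)CC/C=C(\C)CCC=C(C)C
F8 | step 8 | methyl (3R,6E)-3-ethenyl-3,7,11-trimethyldodeca-6,10-dienoate | COC(=O)C[C@](C)(C=C)CC/C=C(\C)CCC=C(C)C
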